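To whoever takes the bench: the amounts are what we have to go on. Five flasks are running, identical except for the substrate charge.

| flask | substrate | reagent | remark | time |
|---|---|---|---|---|
| Saturday's | 0.11 M | 0.48 M | run made earlier |  |
| Sunday's | 2.2 M | 0.48 M | run made earlier |  |
| delta | 0.10 M | 0.480 M |  | 6.0 h |
| zeta | 0.20 M | 0.480 M |  | 6.0 h |
| gamma | 0.40 M | 0.480 M |  | 6.0 h |
| beta | 0.80 M | 0.480 M |  | 6.0 h |
| eta | 1.5 M | 0.480 M |  | 6.0 h |

- [product] (only what is free in solution) at the end for delta, zeta, gamma, beta, eta, in this order
- how the row runs (rises, then falls / falls, then rises / falls all the way / rises all the way / hardly changes)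

- the earlier runs were read with a standard deviation of 1.5 percentage points
- a reading or a percentage of product counts all its forms, free or not
- the concentration of product that is asked is that of its free form alone
- "hardly changes" means that all values lie within two and a half points (for a concentration: within two and a half percent of the largest)

| run | time / h | product / % |
|---|---|---|
| Saturday's | 1.33 | 3 |
| Saturday's | 2.50 | 11 |
| Saturday's | 4.00 | 24 |
| Saturday's | 5.00 | 34 |
| Saturday's | 6.00 | 44 |
| Sunday's | 1.33 | 0 |
| Sunday's | 2.50 | 0 |
| Sunday's | 4.00 | 0 |
| Sunday's | 5.00 | 0 |
| Sunday's | 6.00 | 1 |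

(each reading ± 1.5 percentage points)

Saturday's last reading, 44.0%, we call the excess-reagent yield: the share of the charged substrate found as product at the end, with 4.36 reagent per substrate. Sunday's flask had 0.218 reagent per substrate and read 1%, far less than Saturday's, though within about its scatter of zero.

Our own reckoning treats the shortfall as a correction to one line, c(product) = Y · c(substrate). Delta has 4.80 reagent per substrate, more than Saturday's, so we commit to 0.0440 M there, taking the bound part of the product in that flask as small. Flasks further along have less reagent per substrate, so they should fall below the line and, nearer Sunday's ratio, come down. Do not top up the reagent: reagent per substrate is the setting we are reading against.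

The forecast gives 0.034 M, 0.037 M, 0.024 M, 0.011 M and 0.005 M, a row that rises, then falls, and calls itself “an envelope estimate, not a determined mechanism”. At delta it stands below our figure.

The flasks give 0.0441 M, 0.0708 M, 0.0768 M, 0.0282 M and 0.00440 M: the row rises, then falls, turning at 0.32 M substrate.

    reagent + intermediate B ⇌ intermediate C (K = 2.40 /M, k = 2.90 × 10⁻⁵ /M/s)
    substrate → intermediate B (k = 3.30 × 10⁻⁵ /s)
    substrate + reagent → intermediate A (k = 5.10 × 10⁻⁴ /M/s)
    reagent + intermediate D → product (k = 2.20 × 10⁻⁴ /M/s)
    substrate + product ⇌ idle adduct, settled at all times (K = 1.80 /M)
    intermediate A → intermediate D (k = 1.20 × 10⁻⁴ /s)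

In eta, reagent is the limiting reagent, with 0.0151% of its charge left beside 32.7% of the substrate. Delta's 0.0441 M stands on the line at 0.0440 M. Zeta's line gives 0.0880 M, and zeta holds 0.0708 M free, with 35.6% of its substrate charge as product, bound forms counted, and 49.5% of its reagent still present.

(The data were generated by integration with made-up constants; the scatter is artificial.)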